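## Analysis of the target

The target is a cyclohexane fused to an oxirane (a 7-oxabicyclo[4.1.0]heptane) in which all six ring carbons carry oxygen. Numbering used here: C1 is the fully substituted oxirane carbon that bears the benzoyloxymethyl carbon C7, C2 and C3 carry the acetates, C4 and C5 the free hydroxyls, and C6 is the oxirane CH. The configuration is 1S,2R,3S,4R,5R,6S. With the ring drawn flat, the oxirane oxygen, O2 and O4 lie on the lower face and C7, O3 and O5 on the upper face, so the substituents alternate from C2 to C5 while O1 and O2 are cis.

The sensitive groups are the oxirane (acid, nucleophiles, participation by neighbouring ester carbonyls) and three esters that can migrate to the free O4/O5 diol under base. The difficulty is that six contiguous stereocentres, one of them quaternary, carry oxygen in three different states on a skeleton whose oxygen pattern is almost C2-symmetric; only C7 breaks that symmetry.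

The strategy rests on one feature. O1/O2 are cis on the lower face, and the lower-face oxirane bond at C6 can come from an upper-face C6–O leaving group, cis to O5, displaced by O1. Both C1/C2 and C5/C6 are then cis-diols, each anti to the neighbouring oxygen of the trans C3/C4 pair. That is the double syn-dihydroxylation product of a 3,4-trans-dioxygenated cyclohexa-1,5-diene, and the trans C3/C4 pair in this absolute configuration is C5/C4 of (–)-shikimic acid.

## Retrosynthetic reasoning

**22 from 21.** Only the O4–Si bond is cut. The free 4,5-diol is released last, under non-basic conditions, because an acetate next to a free hydroxyl migrates easily under base.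

**21 from 19 (through 20).** The C6–O bond of the oxirane is cut. C1 is tertiary and cannot be the electrophile, so O1 must attack C6 with inversion, which needs a leaving group on the upper face of C6. A 5,6-cyclic sulfate serves twice: it activates O6 and holds O5 as a sulfate monoester after ring closure, so O5 never competes as a nucleophile and never needs a separate protecting group. The forward step has to close a three-membered ring in the presence of three esters and then free O5.

**19 from 16 (through 18 and 17).** The S=O bond, the O2 acetyl and the two S–O bonds are removed in turn. The sulfite is made first because it is the step that tells the two cis-diols apart. The acetate goes on before the sulfite is oxidised, because the oxidant system would cleave a free cis-1,2-diol.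

**16 from 14.** The C1–O, C2–O, C5–O and C6–O bonds are cut together. This is the only disconnection that removes four stereocentres at once and leaves a diene with just two, both taken from the chiral pool. The forward reaction must add to each alkene anti to its allylic oxygen.

**14 from 11.** In shikimate numbering, the C3–O bond and one C6–H are restored, so the forward step is a 1,4-dehydration of an allylic alcohol with transposition of the alkene. A plain base-induced elimination would take the anti-periplanar C4–H instead. A sulfenate-to-sulfoxide rearrangement followed by syn-elimination is chosen because the rearrangement itself fixes where the new alkene forms.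

**11 from 8 (through 9 and 10).** Only protecting groups change: O4 receives its silyl ether while the allylic O3 is masked for one operation. The forward steps must distinguish the two hydroxyls of a cis-diol.

**8 from 1 and 5 (through 7, 4 and 3).** The acetonide, the O5 acetyl, the C7–O benzoyl bond (from benzoyl chloride 5) and the two C7–H bonds are removed, which leads back to (–)-shikimic acid 1. The acetonide is used because it selects the cis C3/C4 diol and so leaves the future acetate oxygen O5 free.

## Alternatives that were turned down

**Alternative 1:** ring closure at C1–C2 by ketyl–carbonyl coupling.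
- Disconnection and key step: an open-chain keto-aldehyde A2, drawn from a sugar lactone by adding the C7 branch and oxidising both chain ends, is treated with SmI2. The C2 aldehyde is reduced to a ketyl that adds to the C1 ketone and gives cyclohexane A1 with the O1/O2 cis-diol.
- For: all ring oxygens and four stereocentres come from the sugar, and no alkene face has to be chosen at C5/C6. On stereocontrol at C3–C6 this route is stronger than the chosen one.
- Against: A2 needs four different protecting groups and a long linear preparation. The closure must set the quaternary C1 and C2 in the right sense relative to C3 and C6, with only chelation and avoidance of neighbouring alkoxy groups as control. A1 then still needs two PMB ethers exchanged for esters, acetonide removal and the same O5/O6 differentiation before the oxirane can close. SmI2 is used in excess.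
- Comparison: the chosen route creates four C–O bonds and four stereocentres in one catalytic step on a seven-carbon skeleton that 1 already provides, with the final acetate and benzoate in place beforehand.

**Alternative 2:** desymmetrisation of a para-quinol by tethered oxa-Michael addition.
- Disconnection and key step: the C2–O bond. The achiral quinol A4 condenses through its tertiary hydroxyl with phenylboronic acid A5. A chiral amine–thiourea catalyst then guides the B–OH group onto one of the two enantiotopic enone β-carbons, giving the cis-fused boronate A3.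
- For: cheap achiral precursors, catalytic asymmetric induction, access to either enantiomer, and the quaternary carbinol with its cis neighbour set in one step. On flexibility it is stronger than a chiral-pool route.
- Against: only C1 and C2 are set. C3, C4, C5 and C6 must follow one at a time under substrate control: α-oxygenation at C3, reduction of the C4 ketone trans to O3, and oxygenation of the remaining enone alkene with transposition to the C1–C6 oxirane. The enantioselectivity for a quinol with an acyloxymethyl group is untested, and such quinols rearrange to phenols under acid.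
- Comparison: the chosen route takes its absolute configuration from 1 without a catalyst screen and sets four centres at once; it gives up access to the other enantiomer.

**Alternative 3:** hydroxyl-directed singlet-oxygen cycloaddition.
- Disconnection and key step: the C1–O and C4–O bonds. The trans-dihydrodiol monoacetate A7, a cyclohexa-1,3-diene with a free C2 hydroxyl, undergoes photo-oxygenation. Hydrogen bonding to the C2 hydroxyl steers the [4+2] addition to the lower face and gives endoperoxide A6.
- For: the quaternary C1–O bond and the C4–O bond form together in the correct relation to O2. Reduction of the O–O bond and a Payne rearrangement from a C5–C6 epoxide would then reach the target's oxirane. After its key step this route could be as short as the chosen one or shorter.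
- Against: A7 is not available from a cheap chiral-pool acid in a few steps and needs a trans-diol to be monoacylated selectively. Hydroxyl steering of singlet oxygen is weak and solvent-dependent, and ene reaction competes. The later epoxidation of C5=C6 would have to occur anti to two allylic hydroxyls, which normally direct syn. Peroxides must be carried through.
- Comparison: the chosen route relies on two osmylations that are each anti to an allylic oxygen and that reinforce each other, and on a precursor reachable from 1 by standard operations.

Key step: step 8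

## Route

Remark on numbering: compounds 1–13 use shikimate numbering (C1 bears C7, C2 is the alkene CH, C3–C5 carry oxygen, C6 is CH2). From 14 on, target numbering is used: C1 = shikimate C1, C2 = C6, C3 = C5, C4 = C4, C5 = C3, C6 = C2. "Shikimyl alcohol" means the C7 carbinol obtained by reducing the carboxyl group of 1.

Assumption: in step 8 the disubstituted C5=C6 alkene is taken to react first; the other order would give the same tetrol.

Step 1
Reactants: 1 (–)-shikimic acid
Product: 3 methyl 3,4-O-isopropylideneshikimate, via methyl shikimate 2 (not isolated)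
Conditions: MeOH, CSA (cat.), reflux; concentrate; 2,2-dimethoxypropane, acetone, rt
Reagents that add atoms: methanol, CO; 2,2-dimethoxypropane, COC(C)(C)OC
Why: Fischer esterification followed by acid-catalysed transketalisation; only the cis C3/C4 diol can close a five-membered dioxolane, so the trans-disposed 5-OH stays free and no stereocentre is touched.

Step 2
Reactants: 3 methyl 3,4-O-isopropylideneshikimate
Product: 4 3,4-O-isopropylideneshikimyl alcohol
Conditions: i-Bu2AlH (3.5 equiv), CH2Cl2, –78 to 0 °C; aq. KNaC4H4O6 work-up
Reagents that add atoms: none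
Why: Hydride reduction of the conjugated ester to the allylic alcohol; the 5-OH is carried as its aluminium alkoxide and the acetonide is inert.

Step 3
Reactants: 4 3,4-O-isopropylideneshikimyl alcohol; 5 benzoyl chloride
Product: 7 5-O-acetyl-7-O-benzoyl-3,4-O-isopropylideneshikimyl alcohol, via 7-O-benzoate 6 (not isolated)
Conditions: 5 (1.05 equiv), pyridine, CH2Cl2, –40 to 0 °C; then Ac2O, DMAP (cat.), rt
Reagents that add atoms: acetic anhydride, CC(=O)OC(C)=O
Why: Acylation with one equivalent of 5 at low temperature discriminates the primary allylic hydroxyl from the secondary 5-OH, and DMAP-catalysed acetylation then caps O5 in the same flask. This installs the future C3 acetate and the C7 benzoate before any sensitive diene exists.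

Step 4
Reactants: 7 5-O-acetyl-7-O-benzoyl-3,4-O-isopropylideneshikimyl alcohol
Product: 8 5-O-acetyl-7-O-benzoylshikimyl alcohol
Conditions: AcOH/H2O (4:1), 40 °C
Reagents that add atoms: none
Why: Mild acid hydrolysis of the acetonide; the esters tolerate aqueous acetic acid and acyl migration from O5 to O4 is slow under acid.

Step 5
Reactants: 8 5-O-acetyl-7-O-benzoylshikimyl alcohol
Product: 9 5-O-acetyl-7-O-benzoyl-3-O-triethylsilylshikimyl alcohol
Conditions: Et3SiCl (1.05 equiv), imidazole, CH2Cl2, –40 °C
Reagents that add atoms: chlorotriethylsilane, CC[Si](Cl)(CC)CC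
Why: Kinetic silylation; the allylic 3-OH is flanked by the sp2 C2–H, whereas the 4-OH sits between two oxygenated sp3 carbons and next to the electron-withdrawing acetate, so one equivalent of chlorosilane should go to O3.

Step 6
Reactants: 9 5-O-acetyl-7-O-benzoyl-3-O-triethylsilylshikimyl alcohol
Product: 11 5-O-acetyl-7-O-benzoyl-4-O-(tert-butyldimethylsilyl)shikimyl alcohol, via bis-silyl ether 10 (not isolated)
Conditions: TBSOTf (1.3 equiv), 2,6-lutidine, CH2Cl2, –78 to –20 °C; then MeOH, PPTS, 0 °C to rt
Reagents that add atoms: tert-butyldimethylsilyl triflate, CC(C)(C)[Si](C)(C)OS(=O)(=O)C(F)(F)F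
Why: The silyl triflate protects the hindered 4-OH; mildly acidic methanolysis then removes the more labile triethylsilyl ether and leaves the tert-butyldimethylsilyl ether, so only the allylic 3-OH is free.

Step 7
Reactants: 11 5-O-acetyl-7-O-benzoyl-4-O-(tert-butyldimethylsilyl)shikimyl alcohol
Product: 14 [(3R,4R)-3-acetoxy-4-(tert-butyldimethylsilyloxy)cyclohexa-1,5-dien-1-yl]methyl benzoate, via allylic sulfenate 12 (not isolated), via tertiary allylic sulfoxide 13 (not isolated)
Conditions: 2,4-(O2N)2C6H3SCl (1.2 equiv), Et3N, CH2Cl2, –20 °C to rt; then ClCH2CH2Cl, 60 °C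
Reagents that add atoms: none
Why: O-Sulfenylation gives sulfenate 12, which undergoes the [2,3]-sigmatropic shift (Mislow–Evans rearrangement run from sulfenate to sulfoxide) to the C1 sulfoxide 13; syn-elimination of this electron-poor aryl sulfoxide can only take a hydrogen from C6, because C2 is vinylic and C7–H sits on an oxygen-bearing carbon. The rearrangement fixes the regiochemistry, the C4–H is not touched, and C4 and C5 keep their configuration.

Step 8
Reactants: 14 [(3R,4R)-3-acetoxy-4-(tert-butyldimethylsilyloxy)cyclohexa-1,5-dien-1-yl]methyl benzoate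
Product: 16 [(1S,2R,3R,4R,5S,6R)-3-acetoxy-4-(tert-butyldimethylsilyloxy)-1,2,5,6-tetrahydroxycyclohexyl]methyl benzoate, via 5,6-diol monoadduct 15 (not isolated)
Conditions: OsO4 (5 mol %), NMO (3 equiv), acetone/H2O (8:1), 0 °C to rt
Reagents that add atoms: osmium tetroxide, O=[Os](=O)(=O)=O; N-methylmorpholine N-oxide, C[N+]1([O-])CCOCC1; water, O
Why: Two Upjohn dihydroxylations run in one flask: each is a suprafacial [3+2] addition of OsO4 to an alkene, hydrolysis of the osmate ester and re-oxidation of osmium by NMO, so the two C–O bonds at each alkene are cis. The closest known reaction type is the osmium-catalysed bis-dihydroxylation of O-protected trans-5,6-dioxygenated cyclohexa-1,3-dienes to conduritols and inositols. No ring closes. C5 and C6 are set by attack on the upper face, anti to the allylic C4 silyl ether; C1 and C2 are set by attack on the lower face, anti to the allylic C3 acetate. The C5=C6 alkene, flanked by a single silyloxy group, should react first, and the upper-face hydroxyl it places at C6 is allylic to C1=C2 and reinforces lower-face attack there; the reverse order is matched in the same way. The step needs π-facial selectivity at both alkenes and full conversion of the slower, acyloxy-flanked trisubstituted alkene; the trans C3/C4 oxygens secure the first, excess NMO and time the second. The CH2OBz group keeps C1=C2 out of conjugation with a carbonyl, so both alkenes stay nucleophilic enough for OsO4.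

Step 9
Reactants: 16 [(1S,2R,3R,4R,5S,6R)-3-acetoxy-4-(tert-butyldimethylsilyloxy)-1,2,5,6-tetrahydroxycyclohexyl]methyl benzoate
Product: 17 5,6-cyclic sulfite of 16
Conditions: SOCl2 (1.05 equiv), imidazole (4.5 equiv), CH2Cl2, –40 °C; then 16, –40 to 0 °C
Reagents that add atoms: thionyl chloride, O=S(Cl)Cl
Why: Cyclic sulfite formation from a cis-1,2-diol with thionyldiimidazole made in the flask; O5 is the only secondary hydroxyl whose carbon is not bonded to the fully substituted C1, so it should be sulfinylated first and then close onto the cis O6, leaving the hindered O1/O2 pair free.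

Step 10
Reactants: 17 5,6-cyclic sulfite of 16
Product: 18 2-O-acetyl-5,6-cyclic sulfite of 16
Conditions: Ac2O (1.5 equiv), pyridine, DMAP (cat.), CH2Cl2, 0 °C to rt
Reagents that add atoms: acetic anhydride, CC(=O)OC(C)=O
Why: Standard acylation; O2 is now the only secondary hydroxyl and the tertiary O1–H is not acetylated under these conditions. The acetate is placed before the oxidation because periodate in step 11 would cleave a free cis-1,2-diol.

Step 11
Reactants: 18 2-O-acetyl-5,6-cyclic sulfite of 16
Product: 19 2-O-acetyl-5,6-cyclic sulfate of 16
Conditions: RuCl3·xH2O (1 mol %), NaIO4 (1.5 equiv), MeCN/EtOAc/H2O, 0 °C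
Reagents that add atoms: sodium periodate, [Na+].[O-]I(=O)(=O)=O
Why: Ruthenium tetroxide, formed catalytically from RuCl3 and NaIO4, oxidises the cyclic sulfite to the cyclic sulfate within minutes at 0 °C; the tertiary alcohol, the esters and the silyl ether are inert.

Step 12
Reactants: 19 2-O-acetyl-5,6-cyclic sulfate of 16
Product: 21 4-O-(tert-butyldimethylsilyl) ether of 22, via sodium epoxy sulfate 20 (not isolated)
Conditions: NaN(SiMe3)2 (1.05 equiv), THF, –78 to 0 °C; then H2O (2 equiv), H2SO4 (cat.), THF, rt
Reagents that add atoms: none
Why: The sodium alkoxide of O1 is axial and anti-periplanar to the axial C6–O bond of the cyclic sulfate, so 3-exo-tet displacement with inversion at C6 closes the oxirane on the lower face (the cyclic-sulfate version of epoxide formation from a trans-hydroxy sulfonate) and leaves O5 as the sulfate monoester 20. Acid-catalysed hydrolysis with a little water then cleaves the S–O bond of the monoester with retention at C5.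

Step 13
Reactants: 21 4-O-(tert-butyldimethylsilyl) ether of 22
Product: 22 [(1S,2R,3S,4R,5R,6S)-2,3-diacetoxy-4,5-dihydroxy-7-oxabicyclo[4.1.0]heptan-1-yl]methyl benzoate
Conditions: HF·pyridine, pyridine, THF, 0 °C to rt
Reagents that add atoms: none
Why: Fluoride cleavage of the silyl ether under buffered, weakly acidic conditions, chosen to avoid base-induced acetyl migration to the freed 4,5-diol; the electron-poor oxirane is expected to survive.

## Compound list

1 | (–)-shikimic acid, (3R,4S,5R)-3,4,5-trihydroxycyclohex-1-ene-1-carboxylic acid | O=C(O)C1=C[C@@H](O)[C@@H](O)[C@H](O)C1 | starting material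
2 | methyl shikimate (methyl ester of 1, configuration unchanged) | COC(=O)C1=C[C@@H](O)[C@@H](O)[C@H](O)C1 | intermediate
3 | methyl 3,4-O-isopropylideneshikimate (cis-fused acetonide on O3/O4, free 5-OH) | COC(=O)C1=C[C@H]2OC(C)(C)O[C@H]2[C@H](O)C1 | intermediate
4 | 3,4-O-isopropylideneshikimyl alcohol (C1–CH2OH, free 5-OH) | OCC1=C[C@H]2OC(C)(C)O[C@H]2[C@H](O)C1 | intermediate
5 | benzoyl chloride | O=C(Cl)c1ccccc1 | starting material
6 | 7-O-benzoyl-3,4-O-isopropylideneshikimyl alcohol (free 5-OH) | O=C(OCC1=C[C@H]2OC(C)(C)O[C@H]2[C@H](O)C1)c1ccccc1 | intermediate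
7 | 5-O-acetyl-7-O-benzoyl-3,4-O-isopropylideneshikimyl alcohol | O=C(OCC1=C[C@H]2OC(C)(C)O[C@H]2[C@H](OC(C)=O)C1)c1ccccc1 | intermediate
8 | 5-O-acetyl-7-O-benzoylshikimyl alcohol (free cis-3,4-diol) | O=C(OCC1=C[C@@H](O)[C@@H](O)[C@H](OC(C)=O)C1)c1ccccc1 | intermediate
9 | 5-O-acetyl-7-O-benzoyl-3-O-triethylsilylshikimyl alcohol (free 4-OH) | O=C(OCC1=C[C@@H](O[Si](CC)(CC)CC)[C@@H](O)[C@H](OC(C)=O)C1)c1ccccc1 | intermediate
10 | 5-O-acetyl-7-O-benzoyl-4-O-(tert-butyldimethylsilyl)-3-O-triethylsilylshikimyl alcohol | O=C(OCC1=C[C@@H](O[Si](CC)(CC)CC)[C@@H](O[Si](C)(C)C(C)(C)C)[C@H](OC(C)=O)C1)c1ccccc1 | intermediate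
11 | 5-O-acetyl-7-O-benzoyl-4-O-(tert-butyldimethylsilyl)shikimyl alcohol (free allylic 3-OH) | O=C(OCC1=C[C@@H](O)[C@@H](O[Si](C)(C)C(C)(C)C)[C@H](OC(C)=O)C1)c1ccccc1 | intermediate
12 | 3-O-(2,4-dinitrophenylsulfenyl) derivative of 11 | O=C(OCC1=C[C@@H](OSc2ccc(cc2[N+](=O)[O-])[N+](=O)[O-])[C@@H](O[Si](C)(C)C(C)(C)C)[C@H](OC(C)=O)C1)c1ccccc1 | intermediate
13 | C1 (2,4-dinitrophenyl) sulfoxide with C2=C3 alkene; sulfur on the face O3 occupied, configuration at sulfur undefined | O=C(OC[C@@]1(S(=O)c2ccc(cc2[N+](=O)[O-])[N+](=O)[O-])C[C@@H](OC(C)=O)[C@H](O[Si](C)(C)C(C)(C)C)C=C1)c1ccccc1 | intermediate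
14 | [(3R,4R)-3-acetoxy-4-(tert-butyldimethylsilyloxy)cyclohexa-1,5-dien-1-yl]methyl benzoate | CC(=O)O[C@H]1[C@H](O[Si](C)(C)C(C)(C)C)C=CC(COC(=O)c2ccccc2)=C1 | intermediate
15 | 5,6-cis-diol of 14 (both hydroxyls on the upper face, C1=C2 intact) | CC(=O)O[C@H]1[C@H](O[Si](C)(C)C(C)(C)C)[C@@H](O)[C@@H](O)C(COC(=O)c2ccccc2)=C1 | intermediate
16 | [(1S,2R,3R,4R,5S,6R)-3-acetoxy-4-(tert-butyldimethylsilyloxy)-1,2,5,6-tetrahydroxycyclohexyl]methyl benzoate (O1, O2 lower face; O5, O6 upper face) | CC(=O)O[C@H]1[C@H](O[Si](C)(C)C(C)(C)C)[C@@H](O)[C@@H](O)[C@@](O)(COC(=O)c2ccccc2)[C@@H]1O | intermediate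
17 | 5,6-cyclic sulfite of 16 (configuration at sulfur undefined) | CC(=O)O[C@H]1[C@H](O[Si](C)(C)C(C)(C)C)[C@H]2OS(=O)O[C@H]2[C@@](O)(COC(=O)c2ccccc2)[C@@H]1O | intermediate
18 | 2-O-acetyl-5,6-cyclic sulfite of 16 | CC(=O)O[C@H]1[C@H](O[Si](C)(C)C(C)(C)C)[C@H]2OS(=O)O[C@H]2[C@@](O)(COC(=O)c2ccccc2)[C@@H]1OC(C)=O | intermediate
19 | 2-O-acetyl-5,6-cyclic sulfate of 16 | CC(=O)O[C@H]1[C@H](O[Si](C)(C)C(C)(C)C)[C@H]2OS(=O)(=O)O[C@H]2[C@@](O)(COC(=O)c2ccccc2)[C@@H]1OC(C)=O | intermediate
20 | sodium 5-O-sulfate of 21 (oxirane closed, O5 as sulfate monoester) | CC(=O)O[C@H]1[C@H](O[Si](C)(C)C(C)(C)C)[C@@H](OS(=O)(=O)[O-])[C@@H]2O[C@]2(COC(=O)c2ccccc2)[C@@H]1OC(C)=O.[Na+] | intermediate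
21 | 4-O-(tert-butyldimethylsilyl) ether of 22 | CC(=O)O[C@H]1[C@H](O[Si](C)(C)C(C)(C)C)[C@@H](O)[C@@H]2O[C@]2(COC(=O)c2ccccc2)[C@@H]1OC(C)=O | intermediate
22 | [(1S,2R,3S,4R,5R,6S)-2,3-diacetoxy-4,5-dihydroxy-7-oxabicyclo[4.1.0]heptan-1-yl]methyl benzoate | CC(=O)O[C@H]1[C@H](O)[C@@H](O)[C@@H]2O[C@]2(COC(=O)c2ccccc2)[C@@H]1OC(C)=O | target

## Step count and least certain steps

Total step count: 13. Longest linear sequence: 13 steps (1 to 22; 5 enters in step 3).

**Step 8 (key step).** The most likely failure is slow or poorly face-selective osmylation of the trisubstituted C1=C2 alkene. It is deactivated by two allylic acyloxy groups, and an acetate is a weaker anti director than an ether. The long reaction time this forces also invites acetyl migration from O3 to the new O2 in the weakly basic medium.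
Fallback, from 14 back to 16: the two additions are staged. With one equivalent of NMO at 0 °C the reaction is stopped at 15, which is isolated and converted with 2,2-dimethoxypropane and PPTS into the 5,6-O-isopropylidene ene-diol F1. Its cis-fused dioxolane occupies the upper face next to C1=C2. Stoichiometric OsO4 in pyridine with NaHSO3 work-up then gives the 1,2-diol 5,6-acetonide F2 from the lower face, and aqueous acetic acid removes the acetonide to return to 16.

**Step 9.** The most likely failure is loss of site selectivity: sulfinylation begins at O2 and closes onto the tertiary O1, or both diols react. Thionyl transfer is irreversible, so the outcome is fixed by the first attack, and the neighbouring silyl ether at C4 may cancel the advantage of O5.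
Fallback, from 14 back to 17: the sulfite is formed before O1 and O2 exist. Diene 14 is mono-dihydroxylated as above to 15, which has only one diol and gives the ene cyclic sulfite F3 with SOCl2 and Et3N. Upjohn dihydroxylation of the remaining alkene, from the lower face anti to both the C3 acetate and the cis-fused sulfite, then delivers 17.

**Step 7.** The most likely failure is an unfavourable sulfenate–sulfoxide equilibrium, because the sulfoxide must sit on a fully substituted carbon. The elimination then needs prolonged heating, and the diene aromatises by loss of acetic acid or silanol.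
Fallback, from 11 back to 14: the allylic alcohol is converted with methyl chloroformate and pyridine into the 3-O-methoxycarbonyl derivative F4. Tsuji–Trost elimination with Pd(PPh3)4 in THF at 50 °C (ionisation to the π-allyl complex, loss of CO2, β-hydride elimination from C6) then gives 14. The carbonate ionises far faster than the benzoate or the acetate, which keeps the site of ionisation defined.

**Step 5.** The most likely failure is insufficient discrimination between O3 and O4 of the cis-diol, giving mixtures of 3-, 4- and bis-silyl ethers.
Fallback, from 8 back to 11: the diol is tied as the 3,4-cyclic orthoformate F5 with HC(OMe)3 and CSA, and brief treatment with aqueous acetic acid opens it to the pseudoaxial 3-O-formate F6, the usual outcome for orthoesters of cis-diols on six-membered rings. TBSOTf and 2,6-lutidine give the 3-O-formyl-4-O-silyl ether F7, and KHCO3 in methanol at 0 °C removes the formate, far faster than the acetate or benzoate, to give 11.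

**Step 12.** Two processes may interfere. In the base stage, transfer of the O2 acetyl or the C7 benzoyl group to the O1 alkoxide competes with ring closure. In the acid stage, the oxirane may open with participation of a neighbouring ester carbonyl.
Fallback, from 16 to 22: a sulfonate replaces the cyclic sulfate, so no acid stage is needed. Chlorotriethylsilane and imidazole silylate the least hindered secondary hydroxyl to give the 5-O-triethylsilyl ether F8. Ac2O in pyridine acetylates the equatorial O2 in preference to the axial O6 (2-O-acetate F9), and MsCl with Et3N gives the 6-O-mesylate F10. NaN(SiMe3)2 closes the oxirane to the 4,5-bis-silyl epoxide F11, and HF·pyridine removes both silyl groups to give 22.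

## Further compounds

F1 | step 8 | 5,6-O-isopropylidene derivative of 15 (C1=C2 intact) | CC(=O)O[C@H]1[C@H](O[Si](C)(C)C(C)(C)C)[C@H]2OC(C)(C)O[C@H]2C(COC(=O)c2ccccc2)=C1
F2 | step 8 | 5,6-O-isopropylidene derivative of 16 (free 1,2-diol) | CC(=O)O[C@H]1[C@H](O[Si](C)(C)C(C)(C)C)[C@H]2OC(C)(C)O[C@H]2[C@@](O)(COC(=O)c2ccccc2)[C@@H]1O
F3 | step 9 | 5,6-cyclic sulfite of 15 (C1=C2 intact) | CC(=O)O[C@H]1[C@H](O[Si](C)(C)C(C)(C)C)[C@H]2OS(=O)O[C@H]2C(COC(=O)c2ccccc2)=C1
F4 | step 7 | 3-O-methoxycarbonyl derivative of 11 | O=C(OCC1=C[C@@H](OC(=O)OC)[C@@H](O[Si](C)(C)C(C)(C)C)[C@H](OC(C)=O)C1)c1ccccc1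
F5 | step 5 | 3,4-O-(methoxymethylidene) cyclic orthoformate of 8 | O=C(OCC1=C[C@H]2OC(OC)O[C@H]2[C@H](OC(C)=O)C1)c1ccccc1
F6 | step 5 | 3-O-formyl derivative of 8 (free 4-OH) | O=C(OCC1=C[C@@H](OC=O)[C@@H](O)[C@H](OC(C)=O)C1)c1ccccc1
F7 | step 5 | 3-O-formyl-4-O-(tert-butyldimethylsilyl) derivative of 8 | O=C(OCC1=C[C@@H](OC=O)[C@@H](O[Si](C)(C)C(C)(C)C)[C@H](OC(C)=O)C1)c1ccccc1
F8 | step 12 | 5-O-triethylsilyl ether of 16 | CC(=O)O[C@H]1[C@H](O[Si](C)(C)C(C)(C)C)[C@@H](O[Si](CC)(CC)CC)[C@@H](O)[C@@](O)(COC(=O)c2ccccc2)[C@@H]1O
F9 | step 12 | 2-O-acetyl-5-O-triethylsilyl derivative of 16 | CC(=O)O[C@H]1[C@H](O[Si](C)(C)C(C)(C)C)[C@@H](O[Si](CC)(CC)CC)[C@@H](O)[C@@](O)(COC(=O)c2ccccc2)[C@@H]1OC(C)=O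
F10 | step 12 | 2-O-acetyl-6-O-methanesulfonyl-5-O-triethylsilyl derivative of 16 | CC(=O)O[C@H]1[C@H](O[Si](C)(C)C(C)(C)C)[C@@H](O[Si](CC)(CC)CC)[C@@H](OS(C)(=O)=O)[C@@](O)(COC(=O)c2ccccc2)[C@@H]1OC(C)=O
F11 | step 12 | 4-O-(tert-butyldimethylsilyl)-5-O-triethylsilyl ether of 22 | CC(=O)O[C@H]1[C@H](O[Si](C)(C)C(C)(C)C)[C@@H](O[Si](CC)(CC)CC)[C@@H]2O[C@]2(COC(=O)c2ccccc2)[C@@H]1OC(C)=O
A1 | alternative 1 | protected 1-C-(4-methoxybenzyloxymethyl)-chiro-inositol with free 1,2-cis-diol (3-O-PMB, 4-O-TBS, 5,6-O-isopropylidene) | COc3ccc(cc3)CO[C@H]1[C@H](O[Si](C)(C)C(C)(C)C)[C@H]2OC(C)(C)O[C@H]2[C@@](O)(COCc2ccc(OC)cc2)[C@@H]1O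
A2 | alternative 1 | open-chain C1 ketone / C2 aldehyde precursor of A1 | O=C[C@@H](OCc1ccc(OC)cc1)[C@H](O[Si](C)(C)C(C)(C)C)[C@H]1OC(C)(C)O[C@H]1C(=O)COCc1ccc(OC)cc1
A3 | alternative 2 | cis-fused phenylboronate of 4-(benzoyloxymethyl)-4,5-dihydroxycyclohex-2-enone | O=C1C=C[C@]2(COC(=O)c3ccccc3)OB(c3ccccc3)O[C@@H]2C1
A4 | alternative 2 | (1-hydroxy-4-oxocyclohexa-2,5-dien-1-yl)methyl benzoate | O=C1C=CC(O)(COC(=O)c2ccccc2)C=C1
A5 | alternative 2 | phenylboronic acid | OB(O)c1ccccc1
A6 | alternative 3 | [8-acetoxy-7-hydroxy-2,3-dioxabicyclo[2.2.2]oct-5-en-1-yl]methyl benzoate (peroxide bridge cis to the 7-hydroxyl) | O[C@@H]1[C@@H](OC(C)=O)[C@H]2C=C[C@]1(COC(=O)c3ccccc3)OO2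
A7 | alternative 3 | (trans-5-acetoxy-6-hydroxycyclohexa-1,3-dien-1-yl)methyl benzoate | O[C@@H]1[C@@H](OC(C)=O)C=CC=C1COC(=O)c1ccccc1
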